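**Strategy.** The target is cut at two adjacent bonds of ring B: the diaryl ether bond O–B1 and the B2–Br bond (ring B numbered B1 ether carbon, B2 Br, B3 Br, B4 OH, B5 Br, B6 H). Both are made in one operation by adding the ring A phenoxide to a ring B aryne spanning B1–B2 and quenching the resulting B2 anion with a bromine donor; the B3 bromine next to the aryne steers oxygen to B1. The aryne precursor is an ortho-silyl aryl triflate (OTf at B1, SiMe3 at B2, Br at B3 and B5, OMe at B4), the partner a fully blocked dibromodimethoxyphenol. Global demethylation then gives the target.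

Key step: step 6

Remark on the chemistry: the target has no stereocentre. Going round ring A from its ether carbon, the substituents are Br, OH, Br, H and OH. Compounds 1, 10 and 12 are assumed to be purchasable.

**Step 1**
Reactants: 1 2,6-dibromohydroquinone (2,6-dibromobenzene-1,4-diol)
Product: 2 3,5-dibromo-4-methoxyphenol
Conditions: MeI (1.05 equiv), KHCO3 (1.1 equiv), DMF, rt to 40 °C, argon
Reagents that add atoms: iodomethane, CI
Why: The hydroxyl flanked by two bromines is markedly more acidic than the other one, so the weak bicarbonate base should ionise essentially only that oxygen, which is then methylated by SN2 (Williamson ether synthesis, acidity-controlled mono-O-alkylation of a dihydric phenol).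

**Step 2**
Reactants: 2 3,5-dibromo-4-methoxyphenol
Product: 3 3,5-dibromo-4-methoxyphenyl isopropylcarbamate
Conditions: iPrNCO, Et3N (cat.), CH2Cl2, rt
Reagents that add atoms: isopropyl isocyanate, CC(C)N=C=O
Why: Amine-catalysed addition of the phenol to the isocyanate (carbamoylation) should give the N-monoalkyl carbamate, which directs ortho-metalation and can later be removed under mild base.

**Step 3**
Reactants: 3 3,5-dibromo-4-methoxyphenyl isopropylcarbamate
Product: 7 3,5-dibromo-4-methoxy-2-(trimethylsilyl)phenyl isopropylcarbamate, via N-silyl carbamate 4 (not isolated), via aryllithium 5 (not isolated), via N-silyl C-silyl carbamate 6 (not isolated)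
Conditions: TBSOTf, TMEDA, Et2O, 0 °C to rt; LiN(iPr)2 (2.1 equiv), THF, −78 °C; Me3SiCl, −78 °C to rt; aq NaHSO4
Reagents that add atoms: chlorotrimethylsilane, C[Si](C)(C)Cl
Why: After transient N-silylation masks the N–H, the ring proton between the carbamate oxygen and a bromine (the two such positions are equivalent by symmetry) is the most acidic and should be removed by LiN(iPr)2, which unlike an alkyllithium does not undergo bromine–lithium exchange (directed ortho-metalation), so that silyl chloride quench and acidic work-up deliver the C-silylated carbamate.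

**Step 4**
Reactants: 7 3,5-dibromo-4-methoxy-2-(trimethylsilyl)phenyl isopropylcarbamate
Product: 9 3,5-dibromo-4-methoxy-2-(trimethylsilyl)phenyl trifluoromethanesulfonate, via silylphenol 8 (not isolated)
Conditions: DBU, Et2NH, MeCN, 40 °C; then PhNTf2, rt
Reagents that add atoms: N-phenylbis(trifluoromethanesulfonimide), O=S(=O)(N(c1ccccc1)S(=O)(=O)C(F)(F)F)C(F)(F)F
Why: Deprotonation of the carbamate N–H should trigger E1cB loss of the phenoxide, with the isocyanate trapped by diethylamine as a urea, and the phenoxide is then O-sulfonylated in the same flask (carbamate cleavage followed by triflation of a phenol).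

**Step 5**
Reactants: 10 2,5-dimethoxyphenol
Product: 11 2,4-dibromo-3,6-dimethoxyphenol
Conditions: NBS (2.05 equiv), MeCN, 0 °C to rt
Reagents that add atoms: N-bromosuccinimide, O=C1CCC(=O)N1Br
Why: In this electrophilic aromatic bromination the free hydroxyl directs to its para and its open ortho position, both of which are also ortho to the 5-methoxy group, whereas the third free position is activated by only one methoxy group and should stay untouched at two equivalents of reagent.

**Step 6**
Reactants: 9 3,5-dibromo-4-methoxy-2-(trimethylsilyl)phenyl trifluoromethanesulfonate; 11 2,4-dibromo-3,6-dimethoxyphenol; 12 bromopentafluorobenzene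
Product: 16 1,3-dibromo-2,5-dimethoxy-4-(2,3,5-tribromo-4-methoxyphenoxy)benzene, via potassium phenoxide 13 (not isolated), via aryne 14 (not isolated), via arylpotassium 15 (not isolated)
Conditions: 11, KH (1.0 equiv), THF, 0 °C; then 18-crown-6, C6F5Br (5 equiv), CsF (3 equiv), slow addition of 9 (1.4 equiv), THF, 0 °C to rt; aq HCl quench
Reagents that add atoms: bromopentafluorobenzene (compound 12), Fc1c(F)c(F)c(Br)c(F)c1F
Why: Proposed new method: fluoride attack on the silicon of 9 expels triflate and generates aryne 14, whose B3 bromine distorts the triple bond so that the oxygen of phenoxide 13 adds at B1, the aryne carbon remote from B3, which places the carbanion at B2 where the neighbouring C–Br bond stabilises it inductively (15); halogen–metal exchange of 15 with the perfluoroaryl bromide, driven by release of the much less basic pentafluorophenyl anion, then installs the B2 bromine. The closest known reaction types are the O-arylation of phenols by arynes from ortho-silylaryl triflates and the aryne 1,2-difunctionalisation in which a heteroatom nucleophile adds and the aryl anion is captured by an electrophilic bromine donor (bromothiolation); pairing an aryloxide with bromine transfer goes beyond both. No ring is closed and no stereocentre is formed. The step needs regioselective oxygen addition, which the B3 bromine and the bulk of the di-ortho-substituted phenoxide should secure, and it needs bromine transfer to outrun protonation and bromide loss from the ortho-bromoaryl anion, which is addressed by a preformed proton-free potassium phenoxide, an ether solvent without acidic C–H bonds, a large excess of donor and low temperature. Carbon bromination of 13 is excluded because both ortho positions and the para position of the phenoxide are substituted, and its low basicity should limit fluoride displacement on the donor.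

**Step 7**
Reactants: 16 1,3-dibromo-2,5-dimethoxy-4-(2,3,5-tribromo-4-methoxyphenoxy)benzene
Product: 17 3,5-dibromo-2-(2,3,5-tribromo-4-hydroxyphenoxy)benzene-1,4-diol
Conditions: BBr3 (8 equiv), CH2Cl2, −78 °C to rt; then H2O, 0 °C, work-up under argon with aq Na2S2O4
Reagents that add atoms: none
Why: Lewis acid-mediated cleavage of the three aryl methyl ethers (O-demethylation with BBr3) should proceed by bromide attack on the O-methyl carbons of the boron-complexed ethers, while the diaryl ether and the aryl bromides are inert and the reductive work-up protects the ring A hydroquinone from air oxidation.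

**Compound list**
1 | 2,6-dibromohydroquinone (2,6-dibromobenzene-1,4-diol) | Oc1cc(Br)c(O)c(Br)c1 | starting material
2 | 3,5-dibromo-4-methoxyphenol | COc1c(Br)cc(O)cc1Br | intermediate
3 | 3,5-dibromo-4-methoxyphenyl isopropylcarbamate | COc1c(Br)cc(OC(=O)NC(C)C)cc1Br | intermediate
4 | 3,5-dibromo-4-methoxyphenyl N-(tert-butyldimethylsilyl)-N-isopropylcarbamate | COc1c(Br)cc(OC(=O)N(C(C)C)[Si](C)(C)C(C)(C)C)cc1Br | intermediate (not isolated)
5 | [2,4-dibromo-6-{[N-(tert-butyldimethylsilyl)-N-isopropylcarbamoyl]oxy}-3-methoxyphenyl]lithium | COc1c(Br)cc(OC(=O)N(C(C)C)[Si](C)(C)C(C)(C)C)c([Li])c1Br | intermediate (not isolated)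
6 | 3,5-dibromo-4-methoxy-2-(trimethylsilyl)phenyl N-(tert-butyldimethylsilyl)-N-isopropylcarbamate | COc1c(Br)cc(OC(=O)N(C(C)C)[Si](C)(C)C(C)(C)C)c([Si](C)(C)C)c1Br | intermediate (not isolated)
7 | 3,5-dibromo-4-methoxy-2-(trimethylsilyl)phenyl isopropylcarbamate | COc1c(Br)cc(OC(=O)NC(C)C)c([Si](C)(C)C)c1Br | intermediate
8 | 3,5-dibromo-4-methoxy-2-(trimethylsilyl)phenol | COc1c(Br)cc(O)c([Si](C)(C)C)c1Br | intermediate (not isolated)
9 | 3,5-dibromo-4-methoxy-2-(trimethylsilyl)phenyl trifluoromethanesulfonate | COc1c(Br)cc(OS(=O)(=O)C(F)(F)F)c([Si](C)(C)C)c1Br | intermediate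
10 | 2,5-dimethoxyphenol | COc1ccc(OC)c(O)c1 | starting material
11 | 2,4-dibromo-3,6-dimethoxyphenol | COc1cc(Br)c(OC)c(Br)c1O | intermediate
12 | bromopentafluorobenzene | Fc1c(F)c(F)c(Br)c(F)c1F | starting material
13 | potassium 2,4-dibromo-3,6-dimethoxyphenoxide | COc1cc(Br)c(OC)c(Br)c1[O-].[K+] | intermediate (not isolated)
14 | 3,5-dibromo-4-methoxybenzyne (3,5-dibromo-4-methoxy-1,2-didehydrobenzene) | COC1=C(Br)C#CC=C1Br | intermediate (not isolated)
15 | [2,4-dibromo-6-(2,4-dibromo-3,6-dimethoxyphenoxy)-3-methoxyphenyl]potassium | COc1cc(Br)c(OC)c(Br)c1Oc1cc(Br)c(OC)c(Br)c1[K] | intermediate (not isolated)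
16 | 1,3-dibromo-2,5-dimethoxy-4-(2,3,5-tribromo-4-methoxyphenoxy)benzene | COc1cc(Br)c(OC)c(Br)c1Oc1cc(Br)c(OC)c(Br)c1Br | intermediate
17 | 3,5-dibromo-2-(2,3,5-tribromo-4-hydroxyphenoxy)benzene-1,4-diol | Oc1cc(Br)c(O)c(Br)c1Oc1cc(Br)c(O)c(Br)c1Br | target

**Step count.** Total: 7 steps. Longest linear sequence: 6 steps (steps 1, 2, 3, 4, 6, 7).

**Steps most likely to fail**

Step 6. Several processes could divert the aryl anion or the aryne: the B2 anion could be protonated before bromine transfer; it could expel the B3 bromide and open a second aryne; the released pentafluorophenyl anion could compete with the phenoxide for the aryne; and the phenoxide could attack the triflyl sulfur of 9 or displace fluoride on the donor. The fallback uses known chemistry, sets out from 1 and 2 and comes back at 16. Exhaustive methylation of 1 (excess MeI, K2CO3, DMF) should give 1,3-dibromo-2,5-dimethoxybenzene F1. Iodination ortho to the unhindered methoxy group (N-iodosuccinimide, CF3CO2H, MeCN) should give 1,3-dibromo-4-iodo-2,5-dimethoxybenzene F2. One-pot oxidation with mCPBA and TsOH followed by 1,3,5-trimethoxybenzene should convert it into (2,4-dibromo-3,6-dimethoxyphenyl)(2,4,6-trimethoxyphenyl)iodonium tosylate F3. Separately, monobromination of 2 ortho to the hydroxyl (NBS, 1.0 equiv, MeCN, 0 °C) should give 2,3,5-tribromo-4-methoxyphenol F4. Metal-free O-arylation of F4 with F3 (KOtBu, THF, rt to 40 °C) should transfer the ring A aryl group and not the trimethoxyphenyl group, and give 16.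

Step 3. The ortho-bromo aryllithium could lose LiBr to an aryne, the bromine could migrate, the carbamoyl group could shift to carbon on warming, or both equivalent positions could be silylated. The fallback replaces deprotonation by iodine–lithium exchange, sets out from 2 and comes back at 9. Mono-iodination of 2 ortho to the hydroxyl (N-iodosuccinimide, 1.0 equiv, TsOH cat., MeCN) should give 3,5-dibromo-2-iodo-4-methoxyphenol F5. O-silylation (hexamethyldisilazane, THF, reflux) should give (3,5-dibromo-2-iodo-4-methoxyphenoxy)trimethylsilane F6. Treatment with n-BuLi (THF, −100 °C) should exchange only the iodine, the aryllithium should undergo retro-Brook rearrangement (silicon from oxygen to carbon) to the lithium salt of 8, and Tf2O in the same flask should give 9.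

Step 1. Site selectivity between the two hydroxyls could be poor, the diol could be methylated twice, or the hydroquinone could be oxidised by air under base. The fallback differentiates the two oxygens by steric hindrance instead of acidity, sets out from 1 and comes back at 2. Silylation of the unhindered hydroxyl (TIPSCl, imidazole, DMF, 0 °C) should give 2,6-dibromo-4-[(triisopropylsilyl)oxy]phenol F7. Methylation of the remaining hindered hydroxyl (MeI, K2CO3, acetone) should give (3,5-dibromo-4-methoxyphenoxy)triisopropylsilane F8. Desilylation (TBAF, THF, 0 °C) should give 2.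

**Further compounds**
F1 | step 6 | 1,3-dibromo-2,5-dimethoxybenzene | COc1cc(Br)c(OC)c(Br)c1
F2 | step 6 | 1,3-dibromo-4-iodo-2,5-dimethoxybenzene | COc1cc(Br)c(OC)c(Br)c1I
F3 | step 6 | (2,4-dibromo-3,6-dimethoxyphenyl)(2,4,6-trimethoxyphenyl)iodonium 4-methylbenzenesulfonate | COc1cc(Br)c(OC)c(Br)c1[I+]c1c(OC)cc(OC)cc1OC.Cc1ccc(cc1)S(=O)(=O)[O-]
F4 | step 6 | 2,3,5-tribromo-4-methoxyphenol | COc1c(Br)cc(O)c(Br)c1Br
F5 | step 3 | 3,5-dibromo-2-iodo-4-methoxyphenol | COc1c(Br)cc(O)c(I)c1Br
F6 | step 3 | (3,5-dibromo-2-iodo-4-methoxyphenoxy)trimethylsilane | COc1c(Br)cc(O[Si](C)(C)C)c(I)c1Br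
F7 | step 1 | 2,6-dibromo-4-[(triisopropylsilyl)oxy]phenol | CC(C)[Si](Oc1cc(Br)c(O)c(Br)c1)(C(C)C)C(C)C
F8 | step 1 | (3,5-dibromo-4-methoxyphenoxy)triisopropylsilane | COc1c(Br)cc(O[Si](C(C)C)(C(C)C)C(C)C)cc1Br
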